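## Analysis of the target

Target 16 is an oxolane (O1, C2–C5) whose C2 and C5 are unsubstituted methylenes. C3 and C4 each carry a hydroxy(4-hydroxy-3-methoxyphenyl)methyl arm; the carbinol carbon on C3 is called Ca and that on C4 Cb. Four contiguous stereocentres run along Ca–C3–C4–Cb: C3 and C4 are both R, which places the arms trans on the ring, Ca is S and Cb is R. The constitution and the trans ring are twofold symmetric, but the molecule is not: the Ca/C3 pair is S/R and the Cb/C4 pair is R/R, so the arms differ only in the sense of the carbinol relative to its ring carbon. The delicate functions are the two para-hydroxybenzylic alcohols. Acid ionises them (quinone methide or benzylic cation, then epimerisation, dehydration or ether formation), hydrogenation catalysts can cleave their C–O bonds, and the free phenols oxidise easily. The synthesis is hard on two counts: absolute control at C3 and C4 of a ring with no substituent on C2 or C5 to relay chirality, and two carbinols of opposite relative sense on otherwise equivalent arms. The plan rests on the bare C2–O1–C5 segment: O1 with its two methylenes is the parent carbonyl ylide, and the trans C3–C4 bond, with Ca and Cb raised to the carbonyl level, is the E double bond of a fumaric acid derivative.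

## Retrosynthetic reasoning

**16 to 15.** The two phenol O–benzyl bonds are cut last. Benzyl ethers survive aryllithium, hydride and oxidant, and their hydrogenolysis needs neither acid nor base, which the benzylic alcohols of 16 would not tolerate.

**15 to 14 to 13.** The unlike carbinol pair cannot come from one twofold-symmetric operation. The Cb–H bond is therefore cut to give ketone 14, whose reduction must be steered by a catalyst to the R carbinol. Ketone 14 is traced to the twofold-symmetric S,S diol 13 by oxidation of one carbinol. The two hydroxyls of 13 are homotopic, so either gives the same 14, and the only issue is to stop after one oxidation.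

**13 to 12.** Both carbinol C–H bonds are cut at once. A single catalyst must reduce the two equivalent aryl ketones of diketone 12 with the same facial sense, which keeps the twofold symmetry as far into the route as possible.

**12 to 7 and 10.** The Ca–aryl and Cb–aryl bonds are cut. Each of the two acyl carbons of bis-amide 7 takes up one molecule of aryllithium 10, made by halogen–lithium exchange from bromide 9, itself the benzyl ether of phenol 8. Cutting here keeps the cycloaddition partner small, brings the arenes in late, and expels the auxiliary as amine 4 in the same step that builds the ketones, so no separate auxiliary removal is needed.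

**7 to 5 and 6 (key disconnection).** The C2–C3 and C4–C5 bonds are cut together. This returns the E alkene of fumaric diamide 5 and the three-atom dipole 6, released from silyl chloromethyl ether 2 by a fluoride source. The forward reaction must close the ring, copy the alkene geometry into the trans C3/C4 relation and choose one alkene face under the influence of the two amine units. This is where the ring, two skeletal bonds and the two ring stereocentres are gained in one operation.

**5 to 3 and 4; 2 to 1.** The two amide C–N bonds are cut to fumaryl chloride 3 and two molecules of amine 4. Ether 2 comes from alcohol 1 by chloromethylation. Both are one-step preparations, so the risk of the route sits in the cycloaddition.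

## Alternatives that were turned down

**Alternative 1:** The Ca–O and Cb–O bonds are traced to a peroxide bridge and C3–C4 to a double bond. Photooxygenation of the ring-locked s-cis diene A1 with singlet oxygen, a suprafacial [4+2] addition, would give the meso cis-diaryl endoperoxide A2.
- For: both C–O bonds form in one step, and the unlike pair Ca (S) / Cb (R) follows directly from the suprafacial addition. On this point it is stronger than the chosen route, which needs an oxidation and a second reduction to make the carbinols differ.
- Against: C3 and C4 are sp2 in A2. After O–O cleavage, hydrogen would have to add anti across a tetrasubstituted alkene to give the trans ring, with a chiral reagent that distinguishes the two mirror-related ways of doing so. Ordinary syn hydrogenation gives the cis ring.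
- Against: that alkene is flanked by two allylic, benzylic C–O bonds prone to hydrogenolysis, the electron-rich styrene units of A1 invite ene and [2+2] reactions of singlet oxygen, and A1 needs several steps of its own.
- Comparison: the chosen strategy fixes C3 and C4, relative and absolute, by mechanism in the ring-forming step and leaves only aryl ketone reductions of a well-understood kind.

**Alternative 2:** Ca–C3 and Cb–C4 are cut and the ring is opened at O1, so that C2 and C5 become the carboxyl carbons of a succinate. Double enolisation of bis(imide) A3 with Bu2BOTf and iPr2NEt, followed by addition to two molecules of aldehyde A4, would give the double aldol A5.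
- For: four stereocentres and both aryl carbinol arms arise in one convergent step. In skeleton building this is more convergent than the chosen route.
- Against: A5 is twofold symmetric, so one carbinol must still be inverted later and nothing is saved there.
- Against: double enolisation of a 1,4-dicarbonyl compound is uncertain, and the first aldolate can lactonise onto the distal imide carbonyl with loss of the auxiliary.
- Against: after reduction of the imides, O1 must be introduced by joining the two primary hydroxyls while two ionisable benzylic hydroxyls compete for the same activated carbons; closure through a benzylic oxygen would put an aryl group on the ring carbon next to oxygen. That forces protection and deprotection steps.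
- Comparison: the chosen strategy closes the oxolane before any benzylic hydroxyl exists, so this chemoselectivity problem never arises.

**Alternative 3:** C2–C3 is cut and Ca is taken back to an aldehyde, which expands the ring to a seven-membered cyclic acetal. Me3SiOTf would ionise the acetal C–O bond to the enol oxygen of A6; the released enolate carbon (future C3) attacks the oxocarbenium carbon (future C2) and the ring contracts to the trans oxolane aldehyde A7.
- For: the contraction is of a known type and favours trans. The two arms emerge different (aldehyde and arylvinyl), so the two carbinols can be set independently without a symmetric diol detour. On this point it is stronger than the chosen route.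
- Against: the single stereocentre of A6 must first be made enantioselectively, and the electron-rich 1-arylvinyl group is a competing nucleophile towards the oxocarbenium ion and the silyl triflate.
- Against: the vinyl group must later be cleaved oxidatively next to an electron-rich arene and then reduced, and Ca must be built by aryl-metal addition to an epimerisable α-branched aldehyde under substrate control only.
- Comparison: each arm costs about three further steps, against one step for both arms at the ketone level in the chosen route.

Key step: step 3

Assumption: amine 4 is bought enantiopure. The facial sense of step 3 follows a steric model; should it prove opposite, the (2R,5R) antipode of 4 is used with no other change.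

## Route

Step 1
Reactants: 1 (trimethylsilyl)methanol
Product: 2 chloromethyl (trimethylsilyl)methyl ether
Conditions: (CH2O)n, HCl (g), 0 °C, neat; dry over CaCl2, distil; use without storage
Reagents that add atoms: paraformaldehyde, as formaldehyde (C=O); hydrogen chloride (Cl)
Why: Acid-promoted chloromethylation of an alcohol: the hemiformal of 1 is converted by HCl into the α-chloro ether with loss of water, and the Me3Si–CH2 bond is inert to anhydrous HCl at 0 °C.

Step 2
Reactants: 3 fumaryl chloride; 4 (2S,5S)-2,5-dimethylpyrrolidine
Product: 5 (2E)-1,4-bis[(2S,5S)-2,5-dimethylpyrrolidin-1-yl]but-2-ene-1,4-dione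
Conditions: 4 (2.1 equiv), Et3N (2.5 equiv), DMAP (cat.), CH2Cl2, 0 °C to rt
Reagents that add atoms: second equivalent of amine 4, the S,S enantiomer of trans-2,5-dimethylpyrrolidine (C[C@H]1CC[C@H](C)N1)
Why: Twofold N-acylation of a secondary amine by a diacid dichloride: each of the two acid chloride groups of 3 takes up one molecule of 4, so two equivalents of the amine end up in 5. The E geometry and the amine stereocentres are untouched, and at 0 °C acylation should outrun conjugate addition of the hindered amine.

Step 3
Reactants: 5 (2E)-1,4-bis[(2S,5S)-2,5-dimethylpyrrolidin-1-yl]but-2-ene-1,4-dione; 2 chloromethyl (trimethylsilyl)methyl ether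
Product: 7 [(3R,4R)-oxolane-3,4-diyl]bis{[(2S,5S)-2,5-dimethylpyrrolidin-1-yl]methanone}, via parent carbonyl ylide 6 (not isolated)
Conditions: CsF, MeCN, rt, 2 added slowly in excess
Reagents that add atoms: none
Why: Fluoride attacks silicon of 2 and the resulting α-oxy carbanion equivalent loses chloride (a 1,3-elimination), which gives the parent carbonyl ylide 6, an electron-rich dipole trapped at once by the electron-poor alkene of 5. The closest known reactions are this same fluoride-triggered ylide cycloaddition onto fumarate esters and thermal dipolar cycloadditions onto unsaturated amides of trans-2,5-dimethylpyrrolidine, in which the amine alone dictates the face. The oxolane closes by a concerted, suprafacial (3+2) cycloaddition that forms C2–C3 and C4–C5 together; should the bonds form one after the other, conjugate addition followed by 5-exo-tet displacement of chloride by the amide enolate leads to the same ring. The trans relation of C3 and C4 is copied from the E alkene and is also the more stable arrangement. Their absolute configuration comes from the auxiliary: each tertiary amide lies s-cis to the alkene, the pyrrolidine carbon on the alkene side holds its methyl group over one face of the neighbouring alkene carbon, and because the twofold axis of 5 is perpendicular to the alkene plane both methyl groups screen the same face. The ylide should therefore bond to both carbons from the open face, which a model places so that the S,S amine gives 3R,4R. The dipole is symmetric, so there is no regiochemistry and no endo/exo question, and the only selectivity needed is between the two alkene faces; the twofold symmetry of the amine secures it without a Lewis acid, which fluoride would not tolerate, because rotation about either C–N bond changes nothing.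

Step 4
Reactants: 8 4-bromo-2-methoxyphenol
Product: 9 1-(benzyloxy)-4-bromo-2-methoxybenzene
Conditions: BnBr, K2CO3, DMF, rt
Reagents that add atoms: benzyl bromide (BrCc1ccccc1)
Why: Williamson ether synthesis on a phenoxide; benzyl is chosen because it withstands the forcing organolithium step that follows.

Step 5
Reactants: 9 1-(benzyloxy)-4-bromo-2-methoxybenzene; 7 [(3R,4R)-oxolane-3,4-diyl]bis{[(2S,5S)-2,5-dimethylpyrrolidin-1-yl]methanone}
Product: 12 [(3R,4R)-oxolane-3,4-diyl]bis[(4-benzyloxy-3-methoxyphenyl)methanone], via (4-benzyloxy-3-methoxyphenyl)lithium 10 (not isolated), via dilithium bis(hemiaminal alkoxide) 11 (not isolated)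
Conditions: 9 (2.5 equiv), n-BuLi (2.5 equiv), THF, −78 °C; then 7 (1 equiv), −78 to 0 °C; aq. NH4Cl
Reagents that add atoms: second equivalent of aryl bromide 9, 1-benzyloxy-4-bromo-2-methoxybenzene (COc1cc(Br)ccc1OCc1ccccc1)
Why: Bromine–lithium exchange followed by nucleophilic acyl substitution of a tertiary amide by an organolithium, with one molecule of 10 adding to each of the two amide carbonyls of 7, so two equivalents of 9 are built into 12. The tetrahedral lithium hemiaminal alkoxide 11 is expected to hold until the aqueous quench, so each carbonyl takes up one aryl group only, and hydrolysis then releases two molecules of amine 4 and the diketone. C3 and C4 keep their configuration as long as addition outruns α-deprotonation, as it does for other α-branched tertiary amides, and trans is in any case the favoured arrangement.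

Step 6
Reactants: 12 [(3R,4R)-oxolane-3,4-diyl]bis[(4-benzyloxy-3-methoxyphenyl)methanone]
Product: 13 (1S,1′S)-[(3R,4R)-oxolane-3,4-diyl]bis[(4-benzyloxy-3-methoxyphenyl)methanol]
Conditions: 1-methyl-3,3-diphenyltetrahydro-1H,3H-pyrrolo[1,2-c][1,3,2]oxazaborole (cat.; whichever enantiomer leads to the S carbinols), BH3·SMe2, THF, −20 °C; MeOH
Reagents that add atoms: none
Why: Corey–Bakshi–Shibata reduction: each ketone binds the ring boron anti to its aryl group and receives hydride from the borane held on nitrogen, so the catalyst enantiomer should decide the sense of the carbinol, and one catalyst acting on two equivalent ketones gives the twofold-symmetric diol. Any intrinsic bias of the α-branched ketone is expected to be small beside catalyst control; a single wrong-face event gives the separable diastereomer 15, which is simply carried forward to step 9.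

Step 7
Reactants: 13 (1S,1′S)-[(3R,4R)-oxolane-3,4-diyl]bis[(4-benzyloxy-3-methoxyphenyl)methanol]
Product: 14 [(3R,4R)-4-[(S)-(4-benzyloxy-3-methoxyphenyl)(hydroxy)methyl]oxolan-3-yl](4-benzyloxy-3-methoxyphenyl)methanone
Conditions: MnO2 (activated), CH2Cl2, rt, stopped near half conversion; 13 and 12 recovered
Reagents that add atoms: none
Why: Benzylic alcohol oxidation on the surface of MnO2 under neutral conditions; the two carbinols are homotopic, so one oxidation gives a single hydroxy ketone whichever end reacts, and unchanged 13 and over-oxidised 12 return to steps 7 and 6. The trans ring keeps 14 open, because a lactol would need a trans-fused bicyclo[3.3.0] skeleton; no stereocentre is formed or endangered.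

Step 8
Reactants: 14 [(3R,4R)-4-[(S)-(4-benzyloxy-3-methoxyphenyl)(hydroxy)methyl]oxolan-3-yl](4-benzyloxy-3-methoxyphenyl)methanone
Product: 15 (S)-(4-benzyloxy-3-methoxyphenyl)[(3R,4R)-4-[(R)-(4-benzyloxy-3-methoxyphenyl)(hydroxy)methyl]oxolan-3-yl]methanol
Conditions: 1-methyl-3,3-diphenyltetrahydro-1H,3H-pyrrolo[1,2-c][1,3,2]oxazaborole (cat.; the enantiomer that gives the R carbinol at Cb), BH3·SMe2 (excess), THF, −20 °C; MeOH
Reagents that add atoms: none
Why: Corey–Bakshi–Shibata reduction with the catalyst antipodal to that of step 6, which should deliver hydride to the opposite ketone face and set Cb as R; the free hydroxyl only consumes one hydride equivalent. The catalyst may here work against a preference of the substrate, but the only diastereomer that a wrong-face reduction can give is 13, which is separated and returned to step 7.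

Step 9
Reactants: 15 (S)-(4-benzyloxy-3-methoxyphenyl)[(3R,4R)-4-[(R)-(4-benzyloxy-3-methoxyphenyl)(hydroxy)methyl]oxolan-3-yl]methanol
Product: 16 (S)-(4-hydroxy-3-methoxyphenyl)[(3R,4R)-4-[(R)-hydroxy(4-hydroxy-3-methoxyphenyl)methyl]oxolan-3-yl]methanol
Conditions: H2 (1 atm), Pd/C, EtOAc, rt, stopped after uptake of two equivalents
Reagents that add atoms: none
Why: Hydrogenolysis of aryl benzyl ethers over palladium on carbon; in a neutral, aprotic solvent without acid these ethers cleave much faster than a secondary benzylic C–OH bond, so both carbinols and all four stereocentres should pass unchanged.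

## Compound list

1 | (trimethylsilyl)methanol | C[Si](C)(C)CO | starting material
2 | chloromethyl (trimethylsilyl)methyl ether | C[Si](C)(C)COCCl | intermediate
3 | fumaryl chloride | O=C(Cl)/C=C/C(=O)Cl | starting material
4 | (2S,5S)-2,5-dimethylpyrrolidine | C[C@H]1CC[C@H](C)N1 | starting material
5 | (2E)-1,4-bis[(2S,5S)-2,5-dimethylpyrrolidin-1-yl]but-2-ene-1,4-dione | C[C@H]1CC[C@H](C)N1C(=O)/C=C/C(=O)N1[C@@H](C)CC[C@@H]1C | intermediate
6 | parent carbonyl ylide (formaldehyde O-methylide) | [CH2-][O+]=C | intermediate
7 | [(3R,4R)-oxolane-3,4-diyl]bis{[(2S,5S)-2,5-dimethylpyrrolidin-1-yl]methanone} | C[C@H]1CC[C@H](C)N1C(=O)[C@H]1COC[C@@H]1C(=O)N1[C@@H](C)CC[C@@H]1C | intermediate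
8 | 4-bromo-2-methoxyphenol | COc1cc(Br)ccc1O | starting material
9 | 1-(benzyloxy)-4-bromo-2-methoxybenzene | COc1cc(Br)ccc1OCc1ccccc1 | intermediate
10 | (4-benzyloxy-3-methoxyphenyl)lithium | [Li]c1ccc(OCc2ccccc2)c(OC)c1 | intermediate
11 | dilithium bis(hemiaminal alkoxide) from twofold addition of 10 to 7 (hemiaminal carbons undefined) | COc1cc(C(O[Li])(N2[C@@H](C)CC[C@@H]2C)[C@H]2COC[C@@H]2C(O[Li])(c2ccc(OCc3ccccc3)c(OC)c2)N2[C@@H](C)CC[C@@H]2C)ccc1OCc1ccccc1 | intermediate
12 | [(3R,4R)-oxolane-3,4-diyl]bis[(4-benzyloxy-3-methoxyphenyl)methanone] | COc1cc(C(=O)[C@H]2COC[C@@H]2C(=O)c2ccc(OCc3ccccc3)c(OC)c2)ccc1OCc1ccccc1 | intermediate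
13 | (1S,1′S)-[(3R,4R)-oxolane-3,4-diyl]bis[(4-benzyloxy-3-methoxyphenyl)methanol] | COc1cc([C@@H](O)[C@H]2COC[C@@H]2[C@H](O)c2ccc(OCc3ccccc3)c(OC)c2)ccc1OCc1ccccc1 | intermediate
14 | [(3R,4R)-4-[(S)-(4-benzyloxy-3-methoxyphenyl)(hydroxy)methyl]oxolan-3-yl](4-benzyloxy-3-methoxyphenyl)methanone | COc1cc([C@@H](O)[C@H]2COC[C@@H]2C(=O)c2ccc(OCc3ccccc3)c(OC)c2)ccc1OCc1ccccc1 | intermediate
15 | (S)-(4-benzyloxy-3-methoxyphenyl)[(3R,4R)-4-[(R)-(4-benzyloxy-3-methoxyphenyl)(hydroxy)methyl]oxolan-3-yl]methanol | COc1cc([C@@H](O)[C@H]2COC[C@@H]2[C@@H](O)c2ccc(OCc3ccccc3)c(OC)c2)ccc1OCc1ccccc1 | intermediate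
16 | (S)-(4-hydroxy-3-methoxyphenyl)[(3R,4R)-4-[(R)-hydroxy(4-hydroxy-3-methoxyphenyl)methyl]oxolan-3-yl]methanol | COc1cc([C@@H](O)[C@H]2COC[C@@H]2[C@@H](O)c2ccc(O)c(OC)c2)ccc1O | target

## Step count and least certain steps

Total: 9 steps. Longest linear sequence: 7 steps (steps 2, 3, 5, 6, 7, 8, 9 from 3 and 4; equally 1, 3, 5–9 from 1).

**Step 3 (key step).**
- What may go wrong: discrimination between the two alkene faces may be modest at room temperature, since only two methyl groups screen one face and the dipole is small. The diamide is also less electrophilic than a fumarate ester, so the ylide may be consumed by self-reaction before it is trapped.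
- Fallback, from 2, rejoining at 13: run the cycloaddition on commercial dimethyl fumarate, a known pairing, to give racemic dimethyl trans-oxolane-3,4-dicarboxylate F1. Treatment with i-PrMgCl and N,O-dimethylhydroxylamine hydrochloride gives the racemic bis(N-methoxy-N-methylamide) F2, which takes up two equivalents of aryllithium 10 to give the racemic diketone F3. Reduction as in step 6 then turns the two enantiomers into diastereomers: 13 and the (3S,4S)-ring diol F4, separated by chromatography. The enantiomeric purity of 13 made this way rests on catalyst control in both series and would have to be checked.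

**Step 5.**
- What may go wrong: the carbonyl groups are shielded by the 2,5-dimethylpyrrolidine, so the aryllithium may act as a base instead. α-Deprotonation would lead to epimerisation or to β-elimination of O1 with ring opening, the addition may simply stall, or early collapse of the tetrahedral intermediate may allow a second addition at the same carbon.
- Fallback, from 7, rejoining at 12: LiH2N·BH3 (lithium amidotrihydroborate) in THF, a small hydride donor known to cleave hindered tertiary amides, gives [(3S,4S)-oxolane-3,4-diyl]dimethanol F5 and frees 4. Dess–Martin periodinane gives (3R,4R)-oxolane-3,4-dicarbaldehyde F6. Addition of two equivalents of 10 at −78 °C gives the bis-carbinol F7 as a mixture of carbinol epimers, and MnO2 oxidises both benzylic alcohols to 12.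

**Step 7.**
- What may go wrong: the second oxidation is as fast as the first, so the reaction is statistical and over-oxidation limits the amount of 14 per pass.
- Fallback, from 13, rejoining at 15: TBSCl (1 equiv) and imidazole give the mono(tert-butyldimethylsilyl) ether F8, with unchanged 13 recycled. Excess MnO2 then oxidises the one free carbinol to completion, giving silyloxy ketone F9. Reduction as in step 8, now without a free hydroxyl, gives F10, and TBAF removes the silyl group to give 15.

**Step 8.**
- What may go wrong: loss of facial selectivity, because the catalyst may have to override a preference of the substrate for the S carbinol, and the alkoxyborane formed from the free hydroxyl may reduce the ketone without the catalyst.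
- Fallback, from 13, rejoining at 15 (steps 7 and 8 bypassed): replace the oxidation–reduction pair by an invertive displacement. Mitsunobu esterification with one equivalent of 4-nitrobenzoic acid (PPh3, DIAD, toluene, 0 °C) inverts one of the two homotopic carbinols to give the (R)-4-nitrobenzoate F11, and K2CO3 in MeOH cleaves the ester to 15. Any retention through benzylic ionisation gives back 13 after methanolysis. Intramolecular ether formation is disfavoured by the trans ring.

## Further compounds

F1 | step 3 | dimethyl trans-oxolane-3,4-dicarboxylate, racemate (both enantiomers written) | COC(=O)[C@H]1COC[C@@H]1C(=O)OC.COC(=O)[C@@H]1COC[C@H]1C(=O)OC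
F2 | step 3 | trans-N3,N4-dimethoxy-N3,N4-dimethyloxolane-3,4-dicarboxamide, racemate (both enantiomers written) | CON(C)C(=O)[C@H]1COC[C@@H]1C(=O)N(C)OC.CON(C)C(=O)[C@@H]1COC[C@H]1C(=O)N(C)OC
F3 | step 3 | trans-oxolane-3,4-diylbis[(4-benzyloxy-3-methoxyphenyl)methanone], racemate (both enantiomers written) | COc1cc(C(=O)[C@H]2COC[C@@H]2C(=O)c2ccc(OCc3ccccc3)c(OC)c2)ccc1OCc1ccccc1.COc1cc(C(=O)[C@@H]2COC[C@H]2C(=O)c2ccc(OCc3ccccc3)c(OC)c2)ccc1OCc1ccccc1
F4 | step 3 | (1S,1′S)-[(3S,4S)-oxolane-3,4-diyl]bis[(4-benzyloxy-3-methoxyphenyl)methanol] | COc1cc([C@@H](O)[C@@H]2COC[C@H]2[C@H](O)c2ccc(OCc3ccccc3)c(OC)c2)ccc1OCc1ccccc1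
F5 | step 5 | [(3S,4S)-oxolane-3,4-diyl]dimethanol | OC[C@H]1COC[C@@H]1CO
F6 | step 5 | (3R,4R)-oxolane-3,4-dicarbaldehyde | O=C[C@H]1COC[C@@H]1C=O
F7 | step 5 | [(3R,4R)-oxolane-3,4-diyl]bis[(4-benzyloxy-3-methoxyphenyl)methanol], mixture of carbinol epimers | COc1cc(C(O)[C@H]2COC[C@@H]2C(O)c2ccc(OCc3ccccc3)c(OC)c2)ccc1OCc1ccccc1
F8 | step 7 | (S)-(4-benzyloxy-3-methoxyphenyl)[(3R,4R)-4-[(S)-(4-benzyloxy-3-methoxyphenyl)(tert-butyldimethylsilyloxy)methyl]oxolan-3-yl]methanol | COc1cc([C@@H](O[Si](C)(C)C(C)(C)C)[C@H]2COC[C@@H]2[C@H](O)c2ccc(OCc3ccccc3)c(OC)c2)ccc1OCc1ccccc1
F9 | step 7 | [(3R,4R)-4-[(S)-(4-benzyloxy-3-methoxyphenyl)(tert-butyldimethylsilyloxy)methyl]oxolan-3-yl](4-benzyloxy-3-methoxyphenyl)methanone | COc1cc([C@@H](O[Si](C)(C)C(C)(C)C)[C@H]2COC[C@@H]2C(=O)c2ccc(OCc3ccccc3)c(OC)c2)ccc1OCc1ccccc1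
F10 | step 7 | (R)-(4-benzyloxy-3-methoxyphenyl)[(3R,4R)-4-[(S)-(4-benzyloxy-3-methoxyphenyl)(tert-butyldimethylsilyloxy)methyl]oxolan-3-yl]methanol | COc1cc([C@@H](O[Si](C)(C)C(C)(C)C)[C@H]2COC[C@@H]2[C@@H](O)c2ccc(OCc3ccccc3)c(OC)c2)ccc1OCc1ccccc1
F11 | step 8 | (R)-(4-benzyloxy-3-methoxyphenyl)[(3R,4R)-4-[(S)-(4-benzyloxy-3-methoxyphenyl)(hydroxy)methyl]oxolan-3-yl]methyl 4-nitrobenzoate | COc1cc([C@@H](O)[C@H]2COC[C@@H]2[C@@H](OC(=O)c2ccc(cc2)[N+](=O)[O-])c2ccc(OCc3ccccc3)c(OC)c2)ccc1OCc1ccccc1
A1 | alternative 1 | (3Z,4Z)-3,4-bis[(4-benzyloxy-3-methoxyphenyl)methylidene]oxolane | COc1cc(/C=C2\COC\C2=C/c2ccc(OCc3ccccc3)c(OC)c2)ccc1OCc1ccccc1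
A2 | alternative 1 | meso cis-1,4-bis(4-benzyloxy-3-methoxyphenyl)-1,4,5,7-tetrahydrofuro[3,4-d][1,2]dioxine | COc1cc([C@H]2OO[C@@H](c3ccc(OCc4ccccc4)c(OC)c3)C3=C2COC3)ccc1OCc1ccccc1
A3 | alternative 2 | 1,4-bis[(4S)-4-benzyl-2-oxo-1,3-oxazolidin-3-yl]butane-1,4-dione | O=C(CCC(=O)N1[C@@H](Cc2ccccc2)COC1=O)N1[C@@H](Cc2ccccc2)COC1=O
A4 | alternative 2 | 4-(benzyloxy)-3-methoxybenzaldehyde | COc1cc(C=O)ccc1OCc1ccccc1
A5 | alternative 2 | twofold-symmetric syn,syn double aldol adduct, 1,4-bis[(4S)-4-benzyl-2-oxo-1,3-oxazolidin-3-yl]-2,3-bis[(4-benzyloxy-3-methoxyphenyl)(hydroxy)methyl]butane-1,4-dione | COc1cc([C@@H](O)[C@@H](C(=O)N2[C@@H](Cc3ccccc3)COC2=O)[C@H](C(=O)N2[C@@H](Cc3ccccc3)COC2=O)[C@H](O)c2ccc(OCc3ccccc3)c(OC)c2)ccc1OCc1ccccc1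
A6 | alternative 3 | (5S)-5-[1-(4-benzyloxy-3-methoxyphenyl)ethenyl]-4,5-dihydro-1,3-dioxepine | C=C(c1ccc(OCc2ccccc2)c(OC)c1)[C@H]1COCOC=C1
A7 | alternative 3 | (3R,4S)-4-[1-(4-benzyloxy-3-methoxyphenyl)ethenyl]oxolane-3-carbaldehyde | O=C[C@H]1COC[C@@H]1C(=C)c1ccc(OCc2ccccc2)c(OC)c1
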